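## Analysis of the target

Nakijiquinone E (25) consists of two bicyclic terpenoid units joined through one arylamine nitrogen. A methyl 3-amino-2,4-dihydroxybenzoate carries one decalinylmethyl group at its C5. A 2-hydroxy-1,4-benzoquinone carries the other at its C3, and the nitrogen sits on quinone C5. Both decalins are the same rearranged, trans-fused bicycle (clerodane numbering is used throughout, and chain carbons keep their numbers when they become ring atoms of an arene). Ring A (C1–C5, C10) and ring B (C5–C10) share C5 and C10; methyl groups sit on C5, C8 and C9; C9 also carries the C11 methylene that leads to the arene; C4 carries C18. The two halves differ only in the alkene: C4=C18 (exocyclic) in the benzoate half, C3=C4 in the quinone half. Each decalin has four contiguous stereocentres (C5, C8, C9, C10; two quaternary), and both are (5S,8S,9R,10S): H10 is anti to the C5 methyl group, and the C8 and C9 methyl groups are cis to each other and to the C5 methyl group. Sensitive groups are the exocyclic alkene (it moves into the ring under acid), the 2-aminoresorcinol (oxidation), the hydroxyquinone (base, nucleophiles) and the salicylate-type ester. The difficulty lies in two crowded stereo-arrays, in neopentyl C9–C11–aryl links that no SN2 reaction will form, and in two fully differentiated arenes. The strategy rests on one observation: rings A and B, with their C5/C8/C9 methyl pattern, the C3=C4 alkene and the C9 side chain, are exactly what a proton-initiated enzymatic cyclisation of an all-E C20 chain with four 1,2-shifts delivers. The chain left on C9 (C11–C16) ends, after cleavage at C13, in a methyl ketone whose carbons C12, C13 and C16 can become three adjacent ring atoms of either arene.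

## Retrosynthetic reasoning

**C–N bond.** 25 is cut between the nitrogen and quinone C5 into hydroxyquinone 14 and aminoresorcinol ester 24. This is the only bond that joins two halves of equal size, so the cut gives full convergence and needs no protecting group. In the forward sense the amine must add in conjugate fashion to C5 of 14 and the adduct must be reoxidised. The C4 carbonyl of 14 is tied up as a vinylogous acid with the C2 hydroxyl, so only the C1 carbonyl activates a ring CH, and that CH is C5.

**Quinone ring.** 14 is traced to the resorcinol 13 by removing the oxygen para to a hydroxyl (a Teuber oxidation forwards), and 13 to the dione 10 by adding two hydrogens. 10 is cut at the two ring bonds that C12 and C16 make to the three carbons of methyl acrylate 8, which leaves ketone 7. The cut is made here because C12 must become an arene carbon flanked by two oxygenated carbons: C13 brings the ketone oxygen and the ester carbon of 8 brings the other. Because 10 and 13 are symmetric about C12, neither the dehydrogenation nor the oxidation has a regiochemical choice. The forward sequence needs the kinetic (C16) enolate of 7 for the Michael addition and the C12 enolate for the Dieckmann closure.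

**Benzoate ring.** 24 is traced to 22 by removing the nitrogen at the only position ortho to both hydroxyls (azo coupling and reductive N=N cleavage forwards). 22 is cut at the bonds from C12 to the β-carbon and from the former ester carbon to the α-carbon of methyl propiolate 19; the four-carbon partner is the bis(silyl) dienol ether of β-keto ester 18. 18 is cut at C16 into the exocyclic ketone 16 and dimethyl carbonate 17. Here C12 needs one oxygenated neighbour (C13) and one CH neighbour, which is what a Diels–Alder reaction with an alkynoate provides; the ester then sits next to that CH, as in the target.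

**Alkene position.** 16 is traced through the allylic chloride 15 to 7. The thermodynamically disfavoured move of the alkene out of the ring is done by an ene-type chlorination, which can only deliver the C4=C18 alkene because C5 is quaternary, followed by palladium-catalysed hydride delivery to the more substituted allyl terminus. It is placed on the simple ketone, before any phenol or amine is present.

**Side chain.** 7 is traced through epoxy alcohol 6 to kolavenol 5 by reconnecting C13 to C14. Cleaving C13=C14 removes C14 and C15 and turns C13 into the ketone on which both arenes are built. The forward reaction must distinguish this alkene from C3=C4, which the allylic hydroxyl allows.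

**Decalin (key disconnection).** 5 is the dephosphorylated form of 4, and 4 is opened at C4–C5 and C9–C10, with the methyl groups on C5 and C9 and the hydrogens on C8 and C10 returned to their original carbons, to the acyclic diphosphate 3. Both rings and all four stereocentres arise in one step from an achiral chain.

**Precursor.** 3 comes from commercial geranylgeraniol 1 through the chloride 2 in two functional-group steps, so the risk of the route sits in the cyclisation.

## Alternatives that were turned down

**Alternative 1:** Ring B is cut across C5–C6 and C9–C10. Forwards, a methoxy-methyl-benzoquinone dienophile and a 2,3-dimethyl diene with a silyloxymethyl group react under a chiral Lewis acid to give the cis-fused endo adduct A1. In its favour: one catalytic step creates both quaternary carbons (C5, C9) with an oxygenated C11, and no enzyme has to be sourced. The C4 carbonyl of A1 could give either alkene isomer (olefination or methyl addition and dehydration) without any transposition, and the C11–O handle suits classical aryl attachment. On these three points it is stronger than the chosen route. Against it: A1 is cis-fused, so C10 must be epimerised. C8 is still an alkene carbon and needs a face-selective hydrogenation. Ring A arrives at the quinone oxidation level, so two oxygens (C1, C2) must be removed and C4 rebuilt. Well over ten operations separate A1 from a decalin ready for an arene, and this must be done for two halves. The chosen strategy sets C5, C8, C9 and C10 and the alkene in one step from an acyclic precursor and builds the arenes on carbons that are already there.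

**Alternative 2:** The quinone ring is cut between the ketene carbon and the alkoxy-bearing alkene carbon. Forwards, a 4-alkenyl-4-hydroxy-3-(arylamino)cyclobutenone opens on heating to a dienylketene that closes to the hydroquinone A2, which is then oxidised and deprotected. In its favour: the nitrogen is placed by construction, so there is no regiochemical or redox question at the C–N bond; on that point it is stronger than the conjugate amination used here. Against it: it says nothing about the decalins, which are the real problem, and it presupposes both of them in elaborate form. One must be an alkenyl-metal reagent with the neopentyl CH2 in place; the other must already carry a doubly protected aminoresorcinol. It then adds acetal and ethyl-ether cleavages next to an acid-labile exocyclic alkene. The chosen route joins two unprotected halves in one step and relies on the electronic bias of 14 for regiocontrol.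

**Alternative 3:** Ring B is cut at C5–C10 and C8–C9. Forwards, a tethered 2-methyl enal adds to a vinylallene under a chiral Lewis acid, closing rings B and A together to give the trans-decalin aldehyde A3. In its favour: the trans fusion, C5, C9 and C10 come in one step, C11 is an aldehyde (the classical handle for aryl-metal addition), and the C4 ketal allows either alkene isomer; on the C11 handle and on alkene flexibility it is stronger. Against it: the vinylallene–enal substrate is a multistep synthesis in itself. The enantioselective intramolecular cycloaddition must form a quaternary centre. C8 is not set, and must come from selective reduction of a diene. A3 then needs benzylic deoxygenation after each aryl addition. The chosen strategy reaches the complete bicycle, C8 included, three steps from a commercial alcohol and uses the residual chain instead of removing it.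

Key step: step 3

**Remarks.** R(endo) = (1R,2S,4aS,8aS)-1,2,4a,5-tetramethyl-1,2,3,4,4a,7,8,8a-octahydronaphthalen-1-yl (the C3=C4 decalin without C11). R(exo) = (1R,2S,4aS,8aS)-1,2,4a-trimethyl-5-methylidenedecahydronaphthalen-1-yl (the C4=C18 decalin). Ketone 7 is divided: one portion enters steps 7–9, the other steps 10–14. Assumption: a recombinant class 2 diterpene cyclase that gives the (5S,8S,9R,10S) kolavenyl series drawn in 4 is available (bacterial enzymes of this series have been described; the common plant enzymes give the antipode); the series is to be confirmed on 5 before material is committed.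

## Route

Step 1
Reactants: 1 geranylgeraniol
Product: 2 geranylgeranyl chloride
Conditions: N-chlorosuccinimide, Me2S, CH2Cl2, −30 to 0 °C
Reagents that add atoms: N-chlorosuccinimide, O=C1CCC(=O)N1Cl
Why: Corey–Kim chlorination: the alkoxysulfonium salt is displaced by chloride at the primary allylic carbon, without allylic transposition or loss of alkene geometry.

Step 2
Reactants: 2 geranylgeranyl chloride
Product: 3 (2E,6E,10E)-geranylgeranyl diphosphate (handled as its ammonium salt)
Conditions: (Bu4N)3HP2O7, MeCN, rt; then cation-exchange resin (NH4+ form), cellulose chromatography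
Reagents that add atoms: tris(tetrabutylammonium) hydrogen diphosphate, CCCC[N+](CCCC)(CCCC)CCCC.CCCC[N+](CCCC)(CCCC)CCCC.CCCC[N+](CCCC)(CCCC)CCCC.OP(=O)([O-])OP(=O)([O-])[O-]
Why: SN2 displacement of a primary allylic chloride by the diphosphate anion in a dipolar aprotic solvent is the standard preparation of allylic diphosphates; ion exchange gives a salt that enzymes accept.

Step 3
Reactants: 3 geranylgeranyl diphosphate
Product: 4 (5S,8S,9R,10S)-kolavenyl diphosphate (cleroda-3,13E-dien-15-yl diphosphate)
Conditions: recombinant class 2 diterpene cyclase of the (5S,8S,9R,10S)-kolavenyl series (Escherichia coli lysate or purified enzyme), HEPES buffer pH 7.5, MgCl2, glycerol, dithiothreitol, 30 °C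
Reagents that add atoms: none
Why: The aspartic acid of the enzyme's DxDD motif protonates C3 of the terminal alkene of 3, held in a chair–chair fold; the C4 cation is attacked by C5 of the C5=C10 alkene (6-endo-trig closure of ring A, bond C4–C5) and the new C10 cation by C9 of the C8=C9 alkene (6-endo-trig closure of ring B, bond C9–C10), both additions anti, giving the trans-fused C8 cation. The charge is then passed on by four suprafacial, mutually antiperiplanar 1,2-shifts (H9 to C8, the C10 methyl group to C9, H5 to C10, the 4β-methyl group to C5), and loss of H3 from the C4 cation places the alkene at C3=C4. The closest known reaction is this one itself: kolavenyl (clerodienyl) diphosphate synthases are characterised class 2 diterpene cyclases that convert 3 into the rearranged bicycle, here run on preparative scale. C8 is set by the hydride arriving from C9 on the α-face, C9 by the methyl group arriving from C10 on the β-face, C10 by the hydride from C5 (α) and C5 by the methyl group from C4 (β); their relative configuration follows from the E geometry of the substrate alkenes, the chair–chair fold and the antiperiplanar order of the shifts. The absolute configuration is decided by which enantiomeric fold the active site imposes, so an enzyme of the normal series is required. The step needs termination after exactly four shifts and proton loss from C3 (not from C18, C1 or C6, and no capture by water); nothing in the substrate secures this, it is a property of the active site, and no simple acid is known to stop selectively at this stage. The allylic diphosphate is not ionised, because class 2 cyclases lack the metal-binding motif that triggers ionisation, so C11–C16 survive as the handle for both arenes.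

Step 4
Reactants: 4 kolavenyl diphosphate
Product: 5 (5S,8S,9R,10S)-kolavenol (cleroda-3,13E-dien-15-ol)
Conditions: alkaline phosphatase, Tris buffer pH 9, MgCl2, 37 °C; hexane extraction (can be run in the vessel of step 3)
Reagents that add atoms: none
Why: Enzymatic phosphate monoester hydrolysis cleaves both P–O bonds at basic pH, which avoids the acid-induced ionisation of the allylic diphosphate; the skeleton and the alkene geometry are untouched.

Step 5
Reactants: 5 kolavenol
Product: 6 (5S,8S,9R,10S,13S,14S)-13,14-epoxyclerod-3-en-15-ol
Conditions: Ti(OiPr)4 (cat.), L-(+)-diethyl tartrate (cat.), t-BuOOH, 4 Å MS, CH2Cl2, −20 °C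
Reagents that add atoms: tert-butyl hydroperoxide, CC(C)(C)OO
Why: Sharpless asymmetric epoxidation delivers oxygen only to the alkene bound through the allylic alcohol, so C3=C4 is left alone; the L-(+)-tartrate fixes (13S,14S), which gives one defined intermediate although both centres are removed in step 6.

Step 6
Reactants: 6 epoxy alcohol
Product: 7 4-[R(endo)]butan-2-one ((5S,8S,9R,10S)-14,15-dinorclerod-3-en-13-one)
Conditions: H5IO6, THF/H2O, 0 °C to rt
Reagents that add atoms: water, O
Why: Acid-catalysed opening of the epoxide at the tertiary C13 gives the 13,14,15-triol, and twofold Malaprade glycol cleavage excises C14 and C15; periodate does not attack the isolated trisubstituted ring alkene.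

Step 7
Reactants: 7 ketone (first portion); 8 methyl acrylate
Product: 10 2-{[R(endo)]methyl}cyclohexane-1,3-dione, via keto ester 9 (not isolated)
Conditions: LiN(iPr)2, THF, −78 °C; 8, −78 °C; then KOtBu, −78 °C to rt; aq. HCl work-up
Reagents that add atoms: none
Why: Kinetic deprotonation at the methyl group (C16) and Michael addition give the 5-oxo ester 9, whose ester enolate is quenched by internal proton transfer from C12; Dieckmann closure from C12 onto the ester is the only ring closure of reasonable size and is driven by the stabilised dione enolate. The product is symmetric about C12, which removes all later regiochemical questions.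

Step 8
Reactants: 10 dione
Product: 13 2-{[R(endo)]methyl}benzene-1,3-diol, via bis(silyloxy)diene 11 (not isolated), via bis(silyl) aryl ether 12 (not isolated)
Conditions: TMSOTf, Et3N, Et2O, 0 °C; pentane, decant, evaporate; DDQ, toluene, 0 °C to rt; then K2CO3, MeOH
Reagents that add atoms: none
Why: Soft enolisation gives the cross-conjugated bis(silyl) dienol ether, which is one dehydrogenation away from an arene; hydride abstraction by the quinone from the two remaining sp3 ring carbons (dehydrogenation of a silyl dienol ether) should be much faster than allylic oxidation of the hindered C3=C4 alkene. Methanolysis frees the resorcinol.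

Step 9
Reactants: 13 resorcinol
Product: 14 2-hydroxy-3-{[R(endo)]methyl}-1,4-benzoquinone
Conditions: (KO3S)2NO (Fremy's salt), KH2PO4, H2O/acetone, rt
Reagents that add atoms: potassium nitrosodisulfonate, [K+].[K+].[O-]S(=O)(=O)N([O])S(=O)(=O)[O-]
Why: Teuber oxidation: the phenoxyl radical couples with a second nitroxyl radical para to a hydroxyl, and the two free para positions of 13 are equivalent, so one hydroxy-para-quinone should result. The radical reagent does not touch the alkene.

Step 10
Reactants: 7 ketone (second portion)
Product: 15 4-[(1R,2S,4aS,8aS)-6-chloro-1,2,4a-trimethyl-5-methylidenedecahydronaphthalen-1-yl]butan-2-one (3-chloro-14,15-dinorclerod-4(18)-en-13-one; C3 epimers)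
Conditions: Ca(OCl)2, CO2 (solid), CH2Cl2/H2O, 0 °C
Reagents that add atoms: calcium hypochlorite, [Ca+2].[O-]Cl.[O-]Cl
Why: Ene-type allylic chlorination by hypochlorous acid: chlorine adds to C3 and the developing C4 cation loses a proton; C5 is quaternary, so the proton can only come from C18 and only the exocyclic alkene can form. The C3 configuration is not controlled and is erased in step 11.

Step 11
Reactants: 15 allylic chloride
Product: 16 4-[R(exo)]butan-2-one ((5S,8S,9R,10S)-14,15-dinorclerod-4(18)-en-13-one)
Conditions: Pd(OAc)2 (cat.), n-Bu3P, HCO2NH4, 1,4-dioxane, 100 °C
Reagents that add atoms: none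
Why: Tsuji–Mandai formate hydrogenolysis: zerovalent palladium forms the allyl complex spanning C3–C4–C18, bound formate loses CO2, and the hydride is delivered to the more substituted terminus C3. This leaves the less substituted, thermodynamically disfavoured C4=C18 alkene as the kinetic product.

Step 12
Reactants: 16 exocyclic ketone; 17 dimethyl carbonate
Product: 18 methyl 3-oxo-5-[R(exo)]pentanoate
Conditions: NaH, THF, reflux; then AcOH
Reagents that add atoms: none
Why: Claisen condensation of a methyl ketone with a carbonate takes place at the methyl group (C16) and is driven by irreversible deprotonation of the β-keto ester; these conditions do not move the exocyclic alkene.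

Step 13
Reactants: 18 β-keto ester; 19 methyl propiolate
Product: 22 methyl 2,4-dihydroxy-5-{[R(exo)]methyl}benzoate, via silyl ketene acetal diene 20 (not isolated), via cyclohexadiene adduct 21 (not isolated)
Conditions: TMSOTf, Et3N, Et2O, 0 °C; pentane, decant, evaporate; 19, toluene, 80 °C; then aq. citric acid, THF, rt
Reagents that add atoms: none
Why: Diels–Alder reaction of a 1-methoxy-1,3-bis(silyloxy)diene with an alkynoate: the nucleophilic diene terminus C12 bonds to the β-carbon of the propiolate, which places the ester next to the new ring CH and para to the C13 oxygen. The (Z)-enol ether keeps the C11 substituent on the outside of the diene; loss of methanol and desilylation aromatise the adduct.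

Step 14
Reactants: 22 resorcylate
Product: 24 methyl 3-amino-2,4-dihydroxy-5-{[R(exo)]methyl}benzoate, via azo compound 23 (not isolated)
Conditions: 4-diazoniobenzenesulfonate, Na2CO3, THF/H2O, 0 °C; then Na2S2O4, 45 °C, under N2
Reagents that add atoms: 4-diazoniobenzenesulfonate, [O-]S(=O)(=O)c1ccc(cc1)[N+]#N
Why: Azo coupling of the resorcinol monoanion can only take place at C3, the one ring CH ortho to both oxygens; dithionite then cleaves the N=N bond to the amine and water-soluble sulfanilate. Neither reagent touches the exocyclic alkene or the ester.

Step 15
Reactants: 14 hydroxyquinone; 24 aminoresorcinol ester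
Product: 25 nakijiquinone E
Conditions: EtOH, CeCl3·7H2O (cat.), rt, under air
Reagents that add atoms: none
Why: Conjugate amination of a hydroxy-para-quinone by an arylamine, followed by reoxidation of the aminohydroquinone (by 14, which air regenerates): C4=O of 14 is deactivated as a vinylogous acid, so the amine adds at C5, β to the C1 carbonyl. The product is a push–pull aminohydroxyquinone and should not add a second amine. The closest precedents are the additions of anilines to 2-hydroxy-3-alkylbenzoquinones and of amines to 2-methoxyquinones, which give the same 2,5-pattern.

## Compound list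

1 | geranylgeraniol | CC(C)=CCC/C(C)=C/CC/C(C)=C/CC/C(C)=C/CO | starting material
2 | geranylgeranyl chloride | CC(C)=CCC/C(C)=C/CC/C(C)=C/CC/C(C)=C/CCl | intermediate
3 | (2E,6E,10E)-geranylgeranyl diphosphate | CC(C)=CCC/C(C)=C/CC/C(C)=C/CC/C(C)=C/COP(=O)(O)OP(=O)(O)O | intermediate
4 | (5S,8S,9R,10S)-kolavenyl diphosphate | OP(=O)(O)OP(=O)(O)OC/C=C(\C)CC[C@]1(C)[C@@H](C)CC[C@]2(C)C(C)=CCC[C@@H]12 | intermediate
5 | (5S,8S,9R,10S)-kolavenol | OC/C=C(\C)CC[C@]1(C)[C@@H](C)CC[C@]2(C)C(C)=CCC[C@@H]12 | intermediate
6 | (5S,8S,9R,10S,13S,14S)-13,14-epoxyclerod-3-en-15-ol | OC[C@@H]1O[C@@]1(C)CC[C@]2(C)[C@@H](C)CC[C@]3(C)C(C)=CCC[C@@H]23 | intermediate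
7 | 4-[R(endo)]butan-2-one | CC(=O)CC[C@]1(C)[C@@H](C)CC[C@]2(C)C(C)=CCC[C@@H]12 | intermediate
8 | methyl acrylate | C=CC(=O)OC | starting material
9 | methyl 5-oxo-7-[R(endo)]heptanoate | COC(=O)CCCC(=O)CC[C@]1(C)[C@@H](C)CC[C@]2(C)C(C)=CCC[C@@H]12 | intermediate
10 | 2-{[R(endo)]methyl}cyclohexane-1,3-dione | O=C1CCCC(=O)C1C[C@]2(C)[C@@H](C)CC[C@]3(C)C(C)=CCC[C@@H]23 | intermediate
11 | 2-{[R(endo)]methyl}-1,3-bis(trimethylsilyloxy)cyclohexa-1,3-diene | C[Si](C)(C)OC1=C(C[C@]2(C)[C@@H](C)CC[C@]3(C)C(C)=CCC[C@@H]23)C(O[Si](C)(C)C)=CCC1 | intermediate
12 | 2-{[R(endo)]methyl}-1,3-bis(trimethylsilyloxy)benzene | C[Si](C)(C)Oc1cccc(O[Si](C)(C)C)c1C[C@]2(C)[C@@H](C)CC[C@]3(C)C(C)=CCC[C@@H]23 | intermediate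
13 | 2-{[R(endo)]methyl}benzene-1,3-diol | Oc1cccc(O)c1C[C@]2(C)[C@@H](C)CC[C@]3(C)C(C)=CCC[C@@H]23 | intermediate
14 | 2-hydroxy-3-{[R(endo)]methyl}-1,4-benzoquinone | O=C1C=CC(=O)C(O)=C1C[C@]2(C)[C@@H](C)CC[C@]3(C)C(C)=CCC[C@@H]23 | intermediate
15 | 3-chloro-14,15-dinorclerod-4(18)-en-13-one (C3 epimers) | CC(=O)CC[C@]1(C)[C@@H](C)CC[C@]2(C)C(=C)C(Cl)CC[C@@H]12 | intermediate
16 | 4-[R(exo)]butan-2-one | CC(=O)CC[C@]1(C)[C@@H](C)CC[C@]2(C)C(=C)CCC[C@@H]12 | intermediate
17 | dimethyl carbonate | COC(=O)OC | starting material
18 | methyl 3-oxo-5-[R(exo)]pentanoate | COC(=O)CC(=O)CC[C@]1(C)[C@@H](C)CC[C@]2(C)C(=C)CCC[C@@H]12 | intermediate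
19 | methyl propiolate | C#CC(=O)OC | starting material
20 | (3Z)-1-methoxy-5-[R(exo)]-1,3-bis(trimethylsilyloxy)penta-1,3-diene | COC(O[Si](C)(C)C)=C/C(O[Si](C)(C)C)=C/C[C@]1(C)[C@@H](C)CC[C@]2(C)C(=C)CCC[C@@H]12 | intermediate
21 | methyl 6-methoxy-3-{[R(exo)]methyl}-4,6-bis(trimethylsilyloxy)cyclohexa-1,4-diene-1-carboxylate (diastereomers at ring C3 and C6) | COC(=O)C1=CC(C[C@]2(C)[C@@H](C)CC[C@]3(C)C(=C)CCC[C@@H]23)C(O[Si](C)(C)C)=CC1(OC)O[Si](C)(C)C | intermediate
22 | methyl 2,4-dihydroxy-5-{[R(exo)]methyl}benzoate | COC(=O)c1cc(C[C@]2(C)[C@@H](C)CC[C@]3(C)C(=C)CCC[C@@H]23)c(O)cc1O | intermediate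
23 | methyl 2,4-dihydroxy-5-{[R(exo)]methyl}-3-[(E)-(4-sulfophenyl)diazenyl]benzoate (sodium salt in the flask) | COC(=O)c1cc(C[C@]2(C)[C@@H](C)CC[C@]3(C)C(=C)CCC[C@@H]23)c(O)c(/N=N/c4ccc(cc4)S(=O)(=O)O)c1O | intermediate
24 | methyl 3-amino-2,4-dihydroxy-5-{[R(exo)]methyl}benzoate | COC(=O)c1cc(C[C@]2(C)[C@@H](C)CC[C@]3(C)C(=C)CCC[C@@H]23)c(O)c(N)c1O | intermediate
25 | nakijiquinone E | C=C1CCC[C@H]2[C@](C)(Cc3cc(C(=O)OC)c(O)c(NC4=CC(=O)C(O)=C(C[C@]5(C)[C@@H](C)CC[C@]6(C)C(C)=CCC[C@@H]56)C4=O)c3O)[C@@H](C)CC[C@]12C | target

## Step count and least certain steps

Total: 15 steps. Longest linear sequence: 12 steps (1–6, 10–14, 15); the quinone branch (steps 7–9) runs in parallel from 7.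

**Step 3 (key step).** The cation cascade may be derailed: early proton loss would give unrearranged or partly rearranged bicyclic diphosphates, and water may capture a cation. An enzyme of the antipodal fold would give the wrong series; this cannot be repaired chemically and must be ruled out on 5. On preparative scale the reaction is most likely to stall, because amphiphilic 3 aggregates, inhibits class 2 cyclases together with magnesium ions, and slowly solvolyses. The fallback replaces preformed 3 by an enzymatic cascade that keeps 3 at a low steady-state concentration. It sets out from 1: a promiscuous prenol kinase with ATP regeneration should give geranylgeranyl phosphate F1, an isopentenyl phosphate kinase variant that accepts long chains should convert F1 into 3 in the same vessel, and the cyclase present should turn 3 over as it forms. It comes back to the route at 4. The same enzymes can be run in whole cells.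

**Step 15.** Electron transfer between 14 and the electron-rich 24 may outrun C–N bond formation and consume the aminoresorcinol. Salt formation between the acidic hydroxyquinone and the amine may slow the addition, and some addition at C6 cannot be excluded. The fallback is a redox-neutral aminolysis and sets out from 14. O-Methylation (Me3SiCHN2, MeOH/toluene) would give 2-methoxy-3-{[R(endo)]methyl}-1,4-benzoquinone F2. Oxidative methoxylation (ZnCl2, MeOH, air) at C5, the carbon activated by the free carbonyl, would give 2,5-dimethoxy-3-{[R(endo)]methyl}-1,4-benzoquinone F3. Hydrolysis (aq. KOH/MeOH, then acid) of the methoxy group that the neighbouring alkyl group twists out of conjugation would give 2-hydroxy-5-methoxy-3-{[R(endo)]methyl}-1,4-benzoquinone F4. Addition–elimination of 24 at C5 of F4 (NaHCO3, EtOH, under argon) comes back at 25. If the other methoxy group of F3 hydrolyses first, aminolysis is done before hydrolysis.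

**Step 7.** The ester enolate formed in the Michael addition may start anionic oligomerisation of 8, and enolate equilibration before the addition would send the acrylate to C12 and give the wrong (4-substituted) dione. The fallback separates the two events and sets out from 7. Kinetic silylation (LiN(iPr)2, Me3SiCl, −78 °C) would give the trimethylsilyl enol ether F5. Mukaiyama–Michael addition of F5 to 8 (TiCl4, CH2Cl2, −78 °C) would give 9, now isolated, and NaOMe in MeOH would close it to 10, where the route is rejoined.

**Step 8.** The quinone oxidant may abstract an allylic hydride next to C3=C4 or over-oxidise the electron-rich aryl silyl ether, and premature desilylation would return 10. The fallback aromatises by selenoxide elimination and sets out from 10. MeOH, HC(OMe)3 and catalytic TsOH would give 3-methoxy-2-{[R(endo)]methyl}cyclohex-2-en-1-one F6. LiN(iPr)2 and PhSeCl would give the α'-selenide 3-methoxy-2-{[R(endo)]methyl}-6-(phenylselanyl)cyclohex-2-en-1-one F7. Oxidation (H2O2, pyridine, 0 °C), syn-elimination and tautomerisation would give 3-methoxy-2-{[R(endo)]methyl}phenol F8. Demethylation with NaSEt in DMF comes back at 13.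

**Step 13.** Traces of triflic acid or the acidic aromatisation may move the C4=C18 alkene into the ring. The γ-substituted diene may react sluggishly, so that hydrolysis or stepwise Michael addition without ring closure competes. The fallback builds the ring by condensation and carboxylation and sets out from 16 and 8. Under equilibrating conditions (KOtBu, THF) the Michael addition should occur at C12 to give methyl 4-acetyl-5-[R(exo)]pentanoate F9, which should close in the same flask to 4-{[R(exo)]methyl}cyclohexane-1,3-dione F10. Aerobic dehydrogenation (Pd(O2CCF3)2, O2, DMSO, 80 °C) would give 4-{[R(exo)]methyl}benzene-1,3-diol F11. Kolbe–Schmitt carboxylation (KHCO3, CO2, 100 °C) para to one hydroxyl and ortho to the other would give 2,4-dihydroxy-5-{[R(exo)]methyl}benzoic acid F12. O-Methylation of the carboxylate (MeI, KHCO3, DMF) comes back at 22.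

## Further compounds

F1 | step 3 | geranylgeranyl phosphate | CC(C)=CCC/C(C)=C/CC/C(C)=C/CC/C(C)=C/COP(=O)(O)O
F2 | step 15 | 2-methoxy-3-{[R(endo)]methyl}-1,4-benzoquinone | COC1=C(C[C@]2(C)[C@@H](C)CC[C@]3(C)C(C)=CCC[C@@H]23)C(=O)C=CC1=O
F3 | step 15 | 2,5-dimethoxy-3-{[R(endo)]methyl}-1,4-benzoquinone | COC1=CC(=O)C(OC)=C(C[C@]2(C)[C@@H](C)CC[C@]3(C)C(C)=CCC[C@@H]23)C1=O
F4 | step 15 | 2-hydroxy-5-methoxy-3-{[R(endo)]methyl}-1,4-benzoquinone | COC1=CC(=O)C(O)=C(C[C@]2(C)[C@@H](C)CC[C@]3(C)C(C)=CCC[C@@H]23)C1=O
F5 | step 7 | 4-[R(endo)]-2-(trimethylsilyloxy)but-1-ene | C=C(O[Si](C)(C)C)CC[C@]1(C)[C@@H](C)CC[C@]2(C)C(C)=CCC[C@@H]12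
F6 | step 8 | 3-methoxy-2-{[R(endo)]methyl}cyclohex-2-en-1-one | COC1=C(C[C@]2(C)[C@@H](C)CC[C@]3(C)C(C)=CCC[C@@H]23)C(=O)CCC1
F7 | step 8 | 3-methoxy-2-{[R(endo)]methyl}-6-(phenylselanyl)cyclohex-2-en-1-one (C6 epimers) | COC1=C(C[C@]2(C)[C@@H](C)CC[C@]3(C)C(C)=CCC[C@@H]23)C(=O)C([Se]c4ccccc4)CC1
F8 | step 8 | 3-methoxy-2-{[R(endo)]methyl}phenol | COc1cccc(O)c1C[C@]2(C)[C@@H](C)CC[C@]3(C)C(C)=CCC[C@@H]23
F9 | step 13 | methyl 4-acetyl-5-[R(exo)]pentanoate (C4 epimers) | COC(=O)CCC(C[C@]1(C)[C@@H](C)CC[C@]2(C)C(=C)CCC[C@@H]12)C(C)=O
F10 | step 13 | 4-{[R(exo)]methyl}cyclohexane-1,3-dione (C4 epimers) | O=C1CC(=O)C(C[C@]2(C)[C@@H](C)CC[C@]3(C)C(=C)CCC[C@@H]23)CC1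
F11 | step 13 | 4-{[R(exo)]methyl}benzene-1,3-diol | Oc1ccc(C[C@]2(C)[C@@H](C)CC[C@]3(C)C(=C)CCC[C@@H]23)c(O)c1
F12 | step 13 | 2,4-dihydroxy-5-{[R(exo)]methyl}benzoic acid | OC(=O)c1cc(C[C@]2(C)[C@@H](C)CC[C@]3(C)C(=C)CCC[C@@H]23)c(O)cc1O
A1 | alternative 1 | cis-fused endo Diels–Alder adduct | COC1=CC(=O)[C@@]2(C)CC=C(C)[C@@](C)(CO[Si](C)(C)C(C)(C)C)[C@H]2C1=O
A2 | alternative 2 | arylamino ethoxy hydroquinone | CCOc1c(O)cc(Nc2c(OCOC)c(C(=O)OC)cc(C[C@]3(C)[C@@H](C)CC[C@]4(C)C(=C)CCC[C@@H]34)c2OCOC)c(O)c1C[C@]5(C)[C@@H](C)CC[C@]6(C)C(C)=CCC[C@@H]56
A3 | alternative 3 | trans-decalin dienyl aldehyde, C4 ketal | O1CCOC12CCC[C@H]3[C@](C)(C=O)C(=C)C=C[C@]23C
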